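**Retrosynthetic overview**

1. The plan rests on ring D: the bond between the quaternary C7a' and C3a' lies in a cyclohexene whose alkene is C6'=C7', and C3a' carries the carboxyl-level carbon C3'. This γ,δ-unsaturated acid pattern is the retron of an ester-enolate Claisen rearrangement.
2. Ring A is cut last at O2–C1 and C1–C7a (carbonylative enol lactonisation of a C7a enol triflate with a C3a pentanoyl group). Ring E is cut at O2'–C1' (oxidative lactonisation of C1'H2OH onto the tertiary C3'–OH). The C3'–O and C3'–C8' bonds come from a C3' ketone through an enol ether oxidised on the convex face.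
3. Ring C is cut at C3'–C6 (5-exo acyl radical closure). Ring D is cut at C3a'–C7a' by Ireland–Claisen ring contraction of δ-lactone 15, where C6' (R) and the (Z)-C7'=C7a' alkene fix both new centres relative to the preset C7.
4. Lactone 15 comes from cyclohexa-1,3-diene (ring B, via epoxide and alkynyl opening), δ-valerolactone (C3'–C6'), ynone reduction (C6'), trans-hydroalumination/iodination and a CH2OH cross-coupling (C1').
5. Ring order: B (purchased) → D (step 11) → C (step 13) → E (step 19) → A (step 22).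

Key step: step 11

Remark: phthalide numbering is used, with primes on the butanoyl half; the sense of step 1 is assumed from the behaviour of indene-type cis-alkenes with the same catalyst, and C8' (21–27, 32, 33) and C3a (30) are carried as mixtures because these centres end sp2.

**Route**

Step 1
Reactants: 1 cyclohexa-1,3-diene
Product: 2 (1S,6R)-7-oxabicyclo[4.1.0]hept-2-ene
Conditions: (S,S)-(salen)MnCl [salen = N,N'-bis(3,5-di-tert-butylsalicylidene)cyclohexane-1,2-diamine dianion] (5 mol %), 4-phenylpyridine N-oxide, aq NaOCl (pH 11), CH2Cl2, 0 °C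
Reagents that add atoms: sodium hypochlorite, [Na+].[O-]Cl
Why: Jacobsen–Katsuki epoxidation of a cis-disubstituted conjugated alkene should oxidise one double bond of the symmetric diene with the facial sense known for indene, which corresponds to the (1S,6R) epoxide; the solution of the volatile epoxide is used directly.

Step 2
Reactants: 2 (1S,6R)-7-oxabicyclo[4.1.0]hept-2-ene
Product: 3 (1R,2S)-2-[(trimethylsilyl)ethynyl]cyclohex-3-en-1-ol
Conditions: Me3SiC≡CH, n-BuLi, THF, −78 °C; BF3·OEt2; then 2, −78 °C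
Reagents that add atoms: ethynyltrimethylsilane, C#C[Si](C)(C)C
Why: BF3-promoted alkynylation of an epoxide (Yamaguchi conditions) should open the activated allylic C–O bond in an SN2 manner with inversion, so the alkynyl group ends trans to the hydroxyl and fixes C7 (S) next to C7a (R).

Step 3
Reactants: 3 (1R,2S)-2-[(trimethylsilyl)ethynyl]cyclohex-3-en-1-ol
Product: 4 (1R,2S)-2-ethynylcyclohex-3-en-1-ol
Conditions: K2CO3 (cat.), MeOH, rt
Reagents that add atoms: none
Why: Methoxide-induced protodesilylation cleaves only the C(sp)–Si bond and leaves the stereocentres untouched.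

Step 4
Reactants: 4 (1R,2S)-2-ethynylcyclohex-3-en-1-ol
Product: 5 triethyl{[(1R,2S)-2-ethynylcyclohex-3-en-1-yl]oxy}silane
Conditions: Et3SiCl, imidazole, CH2Cl2, 0 °C
Reagents that add atoms: chlorotriethylsilane, CC[Si](Cl)(CC)CC
Why: Standard silylation masks the C7a hydroxyl as a triethylsilyl ether that tolerates organolithium, hydride, radical and ylide steps and can later be removed next to a tert-butyldimethylsilyl ether.

Step 5
Reactants: 5 triethyl{[(1R,2S)-2-ethynylcyclohex-3-en-1-yl]oxy}silane; 6 δ-valerolactone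
Product: 8 7-hydroxy-1-[(1S,6R)-6-(triethylsilyloxy)cyclohex-2-en-1-yl]hept-1-yn-3-one, via lithium acetylide 7 (not isolated)
Conditions: n-BuLi, THF, −78 °C; then 6, −78 °C; aq NH4Cl
Reagents that add atoms: none
Why: Acetylide addition to a lactone stops at the tetrahedral lactol alkoxide, which collapses on work-up to the δ-hydroxy ynone carrying C6' as the ketone and C3' as the primary alcohol.

Step 6
Reactants: 8 7-hydroxy-1-[(1S,6R)-6-(triethylsilyloxy)cyclohex-2-en-1-yl]hept-1-yn-3-one
Product: 9 (3R)-1-[(1S,6R)-6-(triethylsilyloxy)cyclohex-2-en-1-yl]hept-1-yne-3,7-diol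
Conditions: Ru[(R,R)-TsNCH(Ph)CH(Ph)NH](p-cymene) (1 mol %), i-PrOH, rt
Reagents that add atoms: none
Why: Noyori asymmetric transfer hydrogenation of an ynone, with the alkynyl group in the role of the aryl group, should give the (R)-carbinol at C6' under catalyst control, and material from the minor enantiomer of 2 becomes a diastereomer that chromatography should remove.

Step 7
Reactants: 9 (3R)-1-[(1S,6R)-6-(triethylsilyloxy)cyclohex-2-en-1-yl]hept-1-yne-3,7-diol
Product: 11 (1Z,3R)-1-iodo-1-[(1R,6R)-6-(triethylsilyloxy)cyclohex-2-en-1-yl]hept-1-ene-3,7-diol, via cyclic alkenylaluminate 10 (not isolated)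
Conditions: NaAlH2(OCH2CH2OMe)2 (4 equiv), THF, 0 °C to rt; then I2, −78 °C
Reagents that add atoms: iodine, II
Why: Hydroxyl-directed trans-hydroalumination of a propargylic alcohol places hydride on C7' and aluminium on C7a' in a five-membered alkoxyaluminate, and iodinolysis with retention should give the (Z)-iodoalkene with iodine cis to C6' and ring B trans to it.

Step 8
Reactants: 11 (1Z,3R)-1-iodo-1-[(1R,6R)-6-(triethylsilyloxy)cyclohex-2-en-1-yl]hept-1-ene-3,7-diol
Product: 13 (6R)-6-{(Z)-2-iodo-2-[(1R,6R)-6-(triethylsilyloxy)cyclohex-2-en-1-yl]ethenyl}oxan-2-one, via lactol 12 (not isolated)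
Conditions: TEMPO (0.2 equiv), PhI(OAc)2 (2.5 equiv), CH2Cl2, rt
Reagents that add atoms: none
Why: Oxoammonium oxidation is selective for the primary alcohol, the aldehyde closes with the C6' hydroxyl to the six-membered lactol, and this is oxidised on to the δ-lactone (oxidative lactonisation of a 1,5-diol).

Step 9
Reactants: 13 (6R)-6-{(Z)-2-iodo-2-[(1R,6R)-6-(triethylsilyloxy)cyclohex-2-en-1-yl]ethenyl}oxan-2-one
Product: 14 (6R)-6-{(Z)-3-hydroxy-2-[(1S,6R)-6-(triethylsilyloxy)cyclohex-2-en-1-yl]prop-1-en-1-yl}oxan-2-one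
Conditions: Bu3SnCH2OH (1.5 equiv), Pd(PPh3)4 (5 mol %), dioxane, 80 °C
Reagents that add atoms: (tributylstannyl)methanol, CCCC[Sn](CCCC)(CCCC)CO
Why: Stille coupling with selective transfer of the α-oxygenated CH2OH group from tin proceeds with retention at the alkenyl carbon, so C1' is installed cis to C6' under neutral conditions that the lactone tolerates.

Step 10
Reactants: 14 (6R)-6-{(Z)-3-hydroxy-2-[(1S,6R)-6-(triethylsilyloxy)cyclohex-2-en-1-yl]prop-1-en-1-yl}oxan-2-one
Product: 15 (6R)-6-{(Z)-3-(triethylsilyloxy)-2-[(1S,6R)-6-(triethylsilyloxy)cyclohex-2-en-1-yl]prop-1-en-1-yl}oxan-2-one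
Conditions: Et3SiCl, imidazole, CH2Cl2, 0 °C
Reagents that add atoms: chlorotriethylsilane, CC[Si](Cl)(CC)CC
Why: Silylation of the primary allylic alcohol without base strong enough to touch the lactone gives the rearrangement substrate.

Step 11
Reactants: 15 (6R)-6-{(Z)-3-(triethylsilyloxy)-2-[(1S,6R)-6-(triethylsilyloxy)cyclohex-2-en-1-yl]prop-1-en-1-yl}oxan-2-one
Product: 18 (1S,2R)-2-[(triethylsilyloxy)methyl]-2-[(1S,6R)-6-(triethylsilyloxy)cyclohex-2-en-1-yl]cyclohex-3-ene-1-carboxylic acid, via trimethylsilyl ketene acetal 16 (not isolated), via trimethylsilyl ester 17 (not isolated)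
Conditions: LiN(iPr)2, Me3SiCl, Et3N, THF, −78 °C; then toluene, 110 °C; then H2O, THF, rt
Reagents that add atoms: none
Why: This is an Ireland–Claisen rearrangement in its lactone ring-contraction form: the cyclic O-silyl ketene acetal 16 undergoes a [3,3] shift that forms C3a'–C7a' and breaks C6'–O, the closest known type being the ester-enolate Claisen ring contraction of alkenyl lactones to cycloalkenecarboxylic acids. Ring D closes through the sigmatropic bond formation itself, in a boat (bicyclo[2.2.2]octane-like) transition state imposed by the two-carbon tether C4'–C5', which also makes the new C6'=C7' alkene cis. C7a' is set by suprafacial transfer of the C6' configuration (R) across the (Z)-alkene, and C3a' by the fixed geometry of the cyclic ketene acetal, so the carboxyl carbon C3' ends cis to C7 and trans to the C1' arm. The step needs only this facial fidelity, which is secured because the tether excludes the chair and the bulky ring B occupies the outside position of the boat; no other enolisable or allylic ester site is present.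

Step 12
Reactants: 18 ring D acid
Product: 19 Se-phenyl selenoester of 18
Conditions: PhSeSePh, Bu3P, CH2Cl2, rt
Reagents that add atoms: diphenyl diselenide, c1ccc(cc1)[Se][Se]c1ccccc1
Why: Phosphine-mediated redox condensation (acyloxyphosphonium, then selenolate) converts the hindered acid into the acyl radical precursor under neutral conditions.

Step 13
Reactants: 19 Se-phenyl selenoester
Product: 20 tricyclic ketone (C3' ketone in ring C, rings B and D cis-fused on the same face of ring C)
Conditions: Bu3SnH (slow addition), AIBN (cat.), benzene, 80 °C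
Reagents that add atoms: none
Why: Acyl radical cyclisation: the C3' acyl radical attacks C6 of the ring B alkene 5-exo-trig, the three-atom tether C3a'–C7a'–C7 enforces the cis B/C fusion (H6 cis to H7), and the C5 radical is reduced by the stannane.

Step 14
Reactants: 20 tricyclic ketone
Product: 21 C3' methoxymethylidene enol ether (E/Z mixture)
Conditions: MeOCH2PPh3Cl, KN(SiMe3)2, THF, 0 °C to rt
Reagents that add atoms: (methoxymethyl)triphenylphosphonium chloride, [Cl-].COC[P+](c1ccccc1)(c1ccccc1)c1ccccc1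
Why: Wittig methoxymethylenation converts the C3' ketone into an electron-rich C3'=C8' enol ether and introduces C8'; the alkene geometry is of no consequence.

Step 15
Reactants: 21 enol ether
Product: 23 α-hydroxy aldehyde (C3'–OH on the face of the C1' arm, C8' formyl), via methoxy epoxide 22 (not isolated)
Conditions: dimethyldioxirane (1.1 equiv), acetone/CH2Cl2, −78 °C; then THF/H2O (pH 7), 0 °C
Reagents that add atoms: dimethyldioxirane, CC1(C)OO1; water, O
Why: Rubottom-type epoxidation of the enol ether, far faster than attack on the isolated ring D alkene, should occur on the convex face of ring C opposite to rings B and D, so the new C3'–O bond is cis to C1', and hydrolysis of the methoxy epoxide releases the aldehyde.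

Step 16
Reactants: 23 α-hydroxy aldehyde
Product: 24 diol (tertiary C3'–OH, secondary C8'–OH bearing n-propyl, C8' epimers)
Conditions: n-PrMgBr (3 equiv), THF, −78 to 0 °C; aq NH4Cl
Reagents that add atoms: propylmagnesium bromide, CCC[Mg]Br
Why: Grignard addition to the aldehyde after deprotonation of the tertiary hydroxyl completes the C8'–C11' chain; the new carbinol centre is oxidised away in step 24.

Step 17
Reactants: 24 diol
Product: 25 C8' tert-butyldimethylsilyl ether
Conditions: t-BuMe2SiOSO2CF3 (1.1 equiv), 2,6-lutidine, CH2Cl2, −78 °C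
Reagents that add atoms: tert-butyldimethylsilyl trifluoromethanesulfonate, CC(C)(C)[Si](C)(C)OS(=O)(=O)C(F)(F)F
Why: Silylation of the secondary hydroxyl, with the tertiary C3'–OH unreactive at low temperature, keeps C8' at the alcohol level so that only one ketone is enolisable in step 20.

Step 18
Reactants: 25 C8' silyl ether
Product: 26 triol (C1'H2OH, C7a–OH, C3'–OH; C8'–OSiMe2tBu)
Conditions: HF·pyridine, pyridine, THF, 0 °C
Reagents that add atoms: none
Why: Buffered fluoride cleaves the two triethylsilyl ethers much faster than the hindered secondary tert-butyldimethylsilyl ether.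

Step 19
Reactants: 26 triol
Product: 28 keto lactone (ring E γ-lactone C1'(=O)–O–C3', C7a ketone, C8'–OSiMe2tBu), via lactol 27 (not isolated)
Conditions: Pr4N[RuO4] (10 mol %), N-methylmorpholine N-oxide (5 equiv), 4 Å sieves, CH2Cl2, rt
Reagents that add atoms: none
Why: Ley–Griffith oxidation takes C1' to the aldehyde, which is trapped as the lactol by the cis C3' hydroxyl and oxidised to the bridged γ-lactone, while C7a–OH becomes the ketone; only a C3' hydroxyl on the face of C1' can close, so ring E confirms the C3' configuration.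

Step 20
Reactants: 28 keto lactone; 29 pentanoyl chloride
Product: 30 β-diketone (pentanoyl on C3a, enol/keto mixture)
Conditions: MgBr2·OEt2, i-Pr2NEt, CH2Cl2, rt
Reagents that add atoms: none
Why: Soft enolisation and C-acylation occurs at C3a, the only unhindered α-position, since the lactone carbonyl has no α-hydrogen, C8' is masked and C7 is tertiary and flanked by the quaternary C7a'.

Step 21
Reactants: 30 β-diketone
Product: 31 enol triflate (C7a–OSO2CF3, C3a=C7a, pentanoyl on C3a)
Conditions: NaH, PhN(SO2CF3)2, THF, 0 °C to rt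
Reagents that add atoms: N-phenylbis(trifluoromethanesulfonimide), O=S(=O)(N(c1ccccc1)S(=O)(=O)C(F)(F)F)C(F)(F)F
Why: O-sulfonylation of the sodium diketonate is expected on the ring oxygen, giving the endocyclic enol triflate favoured for 2-acylcyclohexanones.

Step 22
Reactants: 31 enol triflate
Product: 32 C8' silyl ether of the 8'-dihydro target (rings A to E complete, (Z)-butylidene)
Conditions: PdCl2(PPh3)2 (5 mol %), CO (1 atm), Et3N, DMF, 60 °C
Reagents that add atoms: carbon monoxide, [C-]#[O+]
Why: Carbonylative lactonisation: oxidative addition of the enol triflate to zerovalent palladium and CO insertion give the C7a acylpalladium, which is O-acylated 5-exo by the enolate of the neighbouring pentanoyl ketone (Negishi-type enolate trapping) to close ring A with the (Z)-butylidene geometry.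

Step 23
Reactants: 32 C8' silyl ether
Product: 33 C8' alcohol (8'-dihydro target)
Conditions: HF·pyridine, THF, rt to 40 °C
Reagents that add atoms: none
Why: Acidic fluoride removes the remaining silyl ether without opening either lactone.

Step 24
Reactants: 33 C8' alcohol
Product: 34 CNP0423313.1
Conditions: Dess–Martin periodinane, CH2Cl2, rt
Reagents that add atoms: none
Why: Dess–Martin oxidation of the secondary alcohol gives the butanoyl ketone under neutral conditions that leave the enol lactone, the bridged lactone and the ring D alkene intact.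

**Compound list**

1 | cyclohexa-1,3-diene | C1=CC=CCC1 | starting material
2 | (1S,6R)-7-oxabicyclo[4.1.0]hept-2-ene | [C@H]12O[C@H]1C=CCC2 | intermediate
3 | (1R,2S)-2-[(trimethylsilyl)ethynyl]cyclohex-3-en-1-ol | C[Si](C)(C)C#C[C@@H]1C=CCC[C@H]1O | intermediate
4 | (1R,2S)-2-ethynylcyclohex-3-en-1-ol | C#C[C@@H]1C=CCC[C@H]1O | intermediate
5 | triethyl{[(1R,2S)-2-ethynylcyclohex-3-en-1-yl]oxy}silane | C#C[C@@H]1C=CCC[C@H]1O[Si](CC)(CC)CC | intermediate
6 | δ-valerolactone (oxan-2-one) | O=C1CCCCO1 | starting material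
7 | lithium acetylide of 5 (not isolated) | [Li+].[C-]#C[C@@H]1C=CCC[C@H]1O[Si](CC)(CC)CC | intermediate
8 | 7-hydroxy-1-[(1S,6R)-6-(triethylsilyloxy)cyclohex-2-en-1-yl]hept-1-yn-3-one | OCCCCC(=O)C#C[C@@H]1C=CCC[C@H]1O[Si](CC)(CC)CC | intermediate
9 | (3R)-1-[(1S,6R)-6-(triethylsilyloxy)cyclohex-2-en-1-yl]hept-1-yne-3,7-diol | OCCCC[C@@H](O)C#C[C@@H]1C=CCC[C@H]1O[Si](CC)(CC)CC | intermediate
10 | cyclic alkenylaluminate from 9, aluminium on C7a' and bound to the C6' oxygen, remote alkoxide drawn as sodium salt (not isolated) | [Na+].[Na+].COCCO[Al-]1(OCCOC)O[C@H](CCCC[O-])C=C1[C@@H]2C=CCC[C@H]2O[Si](CC)(CC)CC | intermediate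
11 | (1Z,3R)-1-iodo-1-[(1R,6R)-6-(triethylsilyloxy)cyclohex-2-en-1-yl]hept-1-ene-3,7-diol | OCCCC[C@@H](O)/C=C(\I)[C@@H]1C=CCC[C@H]1O[Si](CC)(CC)CC | intermediate
12 | lactol of 13, (6R)-6-[(Z)-2-iodo-2-(cyclohexenyl)ethenyl]oxan-2-ol (not isolated) | OC1CCC[C@H](/C=C(\I)[C@@H]2C=CCC[C@H]2O[Si](CC)(CC)CC)O1 | intermediate
13 | (6R)-6-{(Z)-2-iodo-2-[(1R,6R)-6-(triethylsilyloxy)cyclohex-2-en-1-yl]ethenyl}oxan-2-one | O=C1CCC[C@H](/C=C(\I)[C@@H]2C=CCC[C@H]2O[Si](CC)(CC)CC)O1 | intermediate
14 | (6R)-6-{(Z)-3-hydroxy-2-[(1S,6R)-6-(triethylsilyloxy)cyclohex-2-en-1-yl]prop-1-en-1-yl}oxan-2-one | O=C1CCC[C@H](/C=C(\CO)[C@@H]2C=CCC[C@H]2O[Si](CC)(CC)CC)O1 | intermediate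
15 | (6R)-6-{(Z)-3-(triethylsilyloxy)-2-[(1S,6R)-6-(triethylsilyloxy)cyclohex-2-en-1-yl]prop-1-en-1-yl}oxan-2-one (Claisen precursor) | O=C1CCC[C@H](/C=C(\CO[Si](CC)(CC)CC)[C@@H]2C=CCC[C@H]2O[Si](CC)(CC)CC)O1 | intermediate
16 | trimethylsilyl ketene acetal of 15 (not isolated) | C[Si](C)(C)OC1=CCC[C@H](/C=C(\CO[Si](CC)(CC)CC)[C@@H]2C=CCC[C@H]2O[Si](CC)(CC)CC)O1 | intermediate
17 | trimethylsilyl ester of 18 (not isolated) | C[Si](C)(C)OC(=O)[C@H]1CCC=C[C@@]1(CO[Si](CC)(CC)CC)[C@@H]2C=CCC[C@H]2O[Si](CC)(CC)CC | intermediate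
18 | (1S,2R)-2-[(triethylsilyloxy)methyl]-2-[(1S,6R)-6-(triethylsilyloxy)cyclohex-2-en-1-yl]cyclohex-3-ene-1-carboxylic acid (ring D acid) | OC(=O)[C@H]1CCC=C[C@@]1(CO[Si](CC)(CC)CC)[C@@H]2C=CCC[C@H]2O[Si](CC)(CC)CC | intermediate
19 | Se-phenyl selenoester of 18 | O=C([Se]c1ccccc1)[C@H]2CCC=C[C@@]2(CO[Si](CC)(CC)CC)[C@@H]3C=CCC[C@H]3O[Si](CC)(CC)CC | intermediate
20 | tricyclic ketone: ring C cyclopentanone (C3'=O) cis-fused to ring B at C6–C7 and to ring D at C3a'–C7a', both six-membered rings on one face of ring C, C1'H2OSiEt3 on the other; C7a–OSiEt3 trans to C7a' | CC[Si](CC)(CC)O[C@@H]1CCC[C@@H]2[C@H]1[C@]3(CO[Si](CC)(CC)CC)C=CCC[C@@H]3C2=O | intermediate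
21 | C3' methoxymethylidene enol ether of 20 (E/Z mixture) | CC[Si](CC)(CC)O[C@@H]1CCC[C@@H]2[C@H]1[C@]3(CO[Si](CC)(CC)CC)C=CCC[C@@H]3C2=COC | intermediate
22 | spiro methoxy epoxide at C3'/C8', oxygen on the face of C1' (not isolated) | CC[Si](CC)(CC)O[C@@H]1CCC[C@@H]2[C@H]1[C@]3(CO[Si](CC)(CC)CC)C=CCC[C@@H]3[C@@]24OC4OC | intermediate
23 | α-hydroxy aldehyde: C3'–OH cis to the C1' arm, C8' formyl | CC[Si](CC)(CC)O[C@@H]1CCC[C@@H]2[C@H]1[C@]3(CO[Si](CC)(CC)CC)C=CCC[C@@H]3[C@]2(O)C=O | intermediate
24 | diol: tertiary C3'–OH, secondary C8'–OH with n-propyl (C8' epimers) | CC[Si](CC)(CC)O[C@@H]1CCC[C@@H]2[C@H]1[C@]3(CO[Si](CC)(CC)CC)C=CCC[C@@H]3[C@]2(O)C(O)CCC | intermediate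
25 | C8' tert-butyldimethylsilyl ether of 24 | CC[Si](CC)(CC)O[C@@H]1CCC[C@@H]2[C@H]1[C@]3(CO[Si](CC)(CC)CC)C=CCC[C@@H]3[C@]2(O)C(CCC)O[Si](C)(C)C(C)(C)C | intermediate
26 | triol: C1'H2OH, C7a–OH, C3'–OH; C8'–OSiMe2tBu | O[C@@H]1CCC[C@@H]2[C@H]1[C@]3(CO)C=CCC[C@@H]3[C@]2(O)C(CCC)O[Si](C)(C)C(C)(C)C | intermediate
27 | ring E lactol (C1' hemiacetal) with C7a ketone (not isolated) | O=C1CCC[C@@H]2[C@H]1[C@]34C=CCC[C@@H]3[C@@]2(C(CCC)O[Si](C)(C)C(C)(C)C)OC4O | intermediate
28 | keto lactone: ring E γ-lactone, C7a ketone, C8'–OSiMe2tBu | O=C1CCC[C@@H]2[C@H]1[C@]34C=CCC[C@@H]3[C@@]2(C(CCC)O[Si](C)(C)C(C)(C)C)OC4=O | intermediate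
29 | pentanoyl chloride | CCCCC(Cl)=O | starting material
30 | β-diketone: 28 with pentanoyl on C3a (enol/keto mixture) | CCCCC(=O)C1CC[C@@H]2[C@H](C1=O)[C@]34C=CCC[C@@H]3[C@@]2(C(CCC)O[Si](C)(C)C(C)(C)C)OC4=O | intermediate
31 | enol triflate: C7a–OSO2CF3, C3a=C7a, pentanoyl on C3a | CCCCC(=O)C=1CC[C@@H]2[C@H](C=1OS(=O)(=O)C(F)(F)F)[C@]34C=CCC[C@@H]3[C@@]2(C(CCC)O[Si](C)(C)C(C)(C)C)OC4=O | intermediate
32 | C8' tert-butyldimethylsilyl ether of the 8'-dihydro target | CCC/C=C1\OC(=O)C2=C1CC[C@@H]1[C@H]2[C@]23C=CCC[C@@H]2[C@@]1(C(CCC)O[Si](C)(C)C(C)(C)C)OC3=O | intermediate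
33 | 8'-dihydro target (C8' alcohol) | CCC/C=C1\OC(=O)C2=C1CC[C@@H]1[C@H]2[C@]23C=CCC[C@@H]2[C@@]1(C(O)CCC)OC3=O | intermediate
34 | CNP0423313.1 | CCC/C=C1\OC(=O)C2=C1CC[C@@H]1[C@H]2[C@]23C=CCC[C@@H]2[C@@]1(C(=O)CCC)OC3=O | target

**Step count and risks**

Total step count: 24. Longest linear sequence: 24 steps (1 to 34).

Steps most likely to fail:

Step 11. The boat transition state carries ring B and the silyloxymethyl group on the terminus that becomes quaternary, so the ketene acetal may decompose or simply hydrolyse back before it rearranges. The fallback sets out from 15 and returns at 18. Methanolysis of 15 (NaOMe cat., MeOH, 0 °C) should give methyl (5R,6Z)-5-hydroxy-8-(triethylsilyloxy)-7-[(1S,6R)-6-(triethylsilyloxy)cyclohex-2-en-1-yl]oct-6-enoate F1. Mitsunobu esterification with hex-5-enoic acid (PPh3, diisopropyl azodicarboxylate) inverts C6' and should give the (S)-allylic hex-5-enoate F2. An acyclic Ireland–Claisen rearrangement (LiN(iPr)2, Me3SiCl, THF/DMPU, −78 °C to rt) then runs through a chair, with the ketene acetal geometry that has the butenyl chain cis to OSiMe3; the remote methyl ester is silylated as a bystander and returns on work-up. It should give the diene acid F3 with the same C3a' and C7a' configurations as 18. Ring-closing metathesis with the second-generation Grubbs catalyst RuCl2(=CHPh)(SIMes)(PCy3) then closes ring D between C6' and C7' and gives 18.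

Step 22. Capture of the C7a acylpalladium by the hindered enolate oxygen may be slow, so that reduction or hydrolysis of the acylpalladium takes over. The fallback sets out from 31 and returns at 32. Hydroxycarbonylation with an external nucleophile (Pd(OAc)2, dppf, CO, KOAc, DMF/H2O) should give the keto acid F4, in equilibrium with its 3-butyl-3-hydroxy lactone. Acid-catalysed dehydrative enol lactonisation (TsOH cat., toluene, 4 Å sieves, 80 °C) should then give 32 as the more stable Z isomer.

Step 9. Transfer of the sp3 hydroxymethyl group from tin to the hindered alkenylpalladium may be slow, leaving time for protodeiodination or for zerovalent palladium to ionise the allylic lactone. The fallback sets out from 13 and returns at 14. Palladium-catalysed formylation (Pd(PPh3)4, CO, Bu3SnH by slow addition, THF, 50 °C), in which CO insertion replaces the slow transmetalation, should give the (Z)-enal F5. Luche reduction (NaBH4, CeCl3·7H2O, MeOH, −40 °C) then gives 14.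

Further compounds
F1 | step 11 | methyl (5R,6Z)-5-hydroxy-8-(triethylsilyloxy)-7-[(1S,6R)-6-(triethylsilyloxy)cyclohex-2-en-1-yl]oct-6-enoate | COC(=O)CCC[C@@H](O)/C=C(\CO[Si](CC)(CC)CC)[C@@H]1C=CCC[C@H]1O[Si](CC)(CC)CC
F2 | step 11 | (S)-allylic hex-5-enoate of F1 (C6' inverted) | C=CCCCC(=O)O[C@@H](CCCC(=O)OC)/C=C(\CO[Si](CC)(CC)CC)[C@@H]1C=CCC[C@H]1O[Si](CC)(CC)CC
F3 | step 11 | acyclic Claisen acid: C3a' bears but-3-enyl, C7a' bears the (E)-alkenyl chain ending in the methyl ester | OC(=O)[C@@H](CCC=C)[C@](/C=C/CCCC(=O)OC)(CO[Si](CC)(CC)CC)[C@@H]1C=CCC[C@H]1O[Si](CC)(CC)CC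
F4 | step 22 | keto acid: C7a–CO2H, C3a pentanoyl (open form of the hydroxy lactone) | OC(=O)C1=C(C(=O)CCCC)CC[C@@H]2[C@H]1[C@]34C=CCC[C@@H]3[C@@]2(C(CCC)O[Si](C)(C)C(C)(C)C)OC4=O
F5 | step 9 | (Z)-enal: C1' formyl cis to C6' on the lactone | O=C1CCC[C@H](/C=C(\C=O)[C@@H]2C=CCC[C@H]2O[Si](CC)(CC)CC)O1
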